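**Retrosynthetic overview**
1. The C4 methylene and the C5 stereocentre are traced back to a cross-conjugated dienone (C4=C5 and C7=C7a) by conjugate hydride addition at C4 and kinetic protonation at C5; C7=C7a in turn comes from a C6 silyl enol ether by Saegusa–Ito dehydrogenation.
2. Key disconnection O1–C7a: the silyl dienol ether opens to a 4-allyl-2,6-dimethoxycyclohexa-2,5-dienone. Its C3a carries two constitutionally identical 2-methoxyenone arms of ring B (C4=C5 and C7a=C7), so C3a becomes a stereocentre only when the C2 oxygen adds to one arm, and the C3 stereocentre is to choose the arm.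
3. The side-chain carbinol (C2, C3) comes from the racemic α-aryl methyl ketone by asymmetric transfer hydrogenation with dynamic kinetic resolution. C3–C3a is disconnected to 4-allyl-2,6-dimethoxyphenol and the silyl enol ether of 1-(3,4,5-trimethoxyphenyl)propan-2-one (oxidative para coupling).
4. The arylacetone is made from 3,4,5-trimethoxyphenylacetic acid through its Weinreb amide.
5. Ring order: carbocyclic ring B is bought as the phenol and dearomatised first; the tetrahydrofuran ring A is closed afterwards, in the key step.

Key step: step 6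

Assumption: one antipode of the TsDPEN ligand is taken to give the (2R)-carbinol, by analogy with methyl ketones that carry one large substituent; a test reaction settles which.
Convention: benzofuran numbering of the target (O1, C2, C3, C3a, C4–C7, C7a) is used for all intermediates; ring A is the tetrahydrofuran ring and ring B the six-membered carbocycle.

**Route**

Step 1
Reactants: 1 3,4,5-trimethoxyphenylacetic acid
Product: 3 N-methoxy-N-methyl-2-(3,4,5-trimethoxyphenyl)acetamide, via acyl imidazolide 2 (not isolated)
Conditions: 1,1'-carbonyldiimidazole, CH2Cl2, rt; then MeNH(OMe)·HCl, rt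
Reagents that add atoms: N,O-dimethylhydroxylamine hydrochloride, CNOC.Cl; 1,1'-carbonyldiimidazole, O=C(n1ccnc1)n1ccnc1 (its imidazole is carried only in 2)
Why: Acyl imidazolide formation followed by aminolysis (Weinreb amide synthesis) is routine for arylacetic acids and avoids an acid chloride that could lose HCl to a ketene.

Step 2
Reactants: 3 N-methoxy-N-methyl-2-(3,4,5-trimethoxyphenyl)acetamide
Product: 5 1-(3,4,5-trimethoxyphenyl)propan-2-one, via bromomagnesium hemiaminal chelate 4 (not isolated)
Conditions: MeMgBr, THF, 0 °C; 1 M HCl work-up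
Reagents that add atoms: methylmagnesium bromide, C[Mg]Br (magnesium and bromine are carried only in 4)
Why: Weinreb ketone synthesis, in which the chelated tetrahedral adduct 4 resists a second addition and releases the methyl ketone only on acidic work-up.

Step 3
Reactants: 5 1-(3,4,5-trimethoxyphenyl)propan-2-one
Product: 6 (Z)-tert-butyldimethyl{[1-(3,4,5-trimethoxyphenyl)prop-1-en-2-yl]oxy}silane (used as the mixture of geometric isomers, Z expected to prevail)
Conditions: TBSOTf, Et3N, CH2Cl2, 0 °C to rt
Reagents that add atoms: tert-butyldimethylsilyl trifluoromethanesulfonate, CC(C)(C)[Si](C)(C)OS(=O)(=O)C(F)(F)F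
Why: Soft enolisation with a silyl triflate and an amine should give the aryl-conjugated silyl enol ether (the benzylic protons are the more acidic and the conjugated isomer the more stable), which places the nucleophilic carbon at the future C3.

Step 4
Reactants: 7 4-allyl-2,6-dimethoxyphenol; 6 (Z)-tert-butyldimethyl{[1-(3,4,5-trimethoxyphenyl)prop-1-en-2-yl]oxy}silane
Product: 8 4-allyl-2,6-dimethoxy-4-[2-oxo-1-(3,4,5-trimethoxyphenyl)propyl]cyclohexa-2,5-dien-1-one (racemic at the benzylic carbon)
Conditions: PhI(OAc)2, (CF3)2CHOH/CH2Cl2 (1:4), −20 °C, 6 in excess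
Reagents that add atoms: none
Why: Oxidative phenol dearomatisation with a carbon π-nucleophile: ligand exchange of the phenol on trivalent iodine and loss of iodobenzene in the ionising fluoroalcohol give a phenoxenium ion, hard oxygen nucleophiles are known to take its methoxy-bearing ortho carbons whereas the soft enol ether β-carbon is expected at the vinylogous para carbon that bears the allyl group, and loss of the silyl group gives the ketone, C3 being formed without control because it is corrected in step 5.

Step 5
Reactants: 8 4-allyl-2,6-dimethoxy-4-[2-oxo-1-(3,4,5-trimethoxyphenyl)propyl]cyclohexa-2,5-dien-1-one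
Product: 9 4-allyl-4-[(1S,2R)-2-hydroxy-1-(3,4,5-trimethoxyphenyl)propyl]-2,6-dimethoxycyclohexa-2,5-dien-1-one
Conditions: RuCl(TsDPEN)(p-cymene) (cat., one antipode, selected to give 9), HCO2H/Et3N (5:2), EtOAc, 40 °C
Reagents that add atoms: none
Why: Noyori-type asymmetric transfer hydrogenation with dynamic kinetic resolution: C3–H is benzylic and α to the ketone, so the ketone enantiomers should interconvert by enolisation in the amine/formic acid medium, the (3S)-ketone is reduced faster because catalyst control for the (2R)-carbinol coincides with Felkin–Anh attack anti to the quaternary carbon (C2 and C3 set together), and the dienone carbonyl, flanked by two methoxy-bearing sp2 carbons, should be reduced far more slowly by the ruthenium hydride.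

Step 6
Reactants: 9 4-allyl-4-[(1S,2R)-2-hydroxy-1-(3,4,5-trimethoxyphenyl)propyl]-2,6-dimethoxycyclohexa-2,5-dien-1-one
Product: 12 (2R,3S,3aS,7aS)-3a-allyl-5,7-dimethoxy-2-methyl-3-(3,4,5-trimethoxyphenyl)-6-(trimethylsilyloxy)-2,3,3a,7a-tetrahydro-1-benzofuran (cis-fused; H7a and allyl on one face, aryl and C4 on the other, 2-methyl trans to aryl), via potassium alkoxide 10 (not isolated), via potassium dienolate 11 (not isolated)
Conditions: KN(SiMe3)2, THF, −78 to −20 °C; then Me3SiCl, Et3N, −78 °C; non-aqueous work-up, crude product used directly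
Reagents that add atoms: chlorotrimethylsilane, C[Si](C)(C)Cl; potassium bis(trimethylsilyl)amide, C[Si](C)(C)[N-][Si](C)(C)C.[K+] (its potassium is carried only in 10 and 11)
Why: KN(SiMe3)2 converts the C2 hydroxyl into potassium alkoxide 10, which adds to the β-carbon (the future C7a) of one 2-methoxyenone arm to give the cross-conjugated potassium dienolate 11, and O-silylation with Me3SiCl fixes it as the silyl dienol ether 12. The closest known reaction type is the intramolecular oxa-Michael desymmetrisation of 4,4-disubstituted cyclohexa-2,5-dienones that carry a β-hydroxyalkyl chain, combined with ordinary enolate O-silylation. Ring A (O1–C2–C3–C3a–C7a) closes in the 5-exo-trig mode, which is geometrically easy because the nucleophile is tethered to the quaternary carbon next to the acceptor. C7a is set by the tether, which can reach the enone only from the face it is attached to, so the ring fusion is cis (H7a and allyl on the same face); C3a is set by the choice of arm, governed by the C3 stereocentre, whose aryl group should end up beside the remaining vinylic C4–H (cis to C4, trans to allyl) with the C2 methyl trans to the aryl. The step needs selection between two diastereotopic enone arms, and this is to be secured by letting the two cis-fused dienolates interconvert through retro-oxa-Michael opening at −20 °C before silylation at −78 °C, so that the isomer in which the aryl faces a ring-bound sp2 C–H instead of the freely rotating allyl methylene should dominate; C3 is not α to a carbonyl and is untouched by the base.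

Step 7
Reactants: 12 (2R,3S,3aS,7aS)-3a-allyl-5,7-dimethoxy-2-methyl-3-(3,4,5-trimethoxyphenyl)-6-(trimethylsilyloxy)-2,3,3a,7a-tetrahydro-1-benzofuran
Product: 13 (2R,3S,3aS)-3a-allyl-5,7-dimethoxy-2-methyl-3-(3,4,5-trimethoxyphenyl)-3,3a-dihydro-1-benzofuran-6(2H)-one
Conditions: Pd(OAc)2 (1.1 equiv), MeCN, rt
Reagents that add atoms: none
Why: Saegusa–Ito oxidation: silicon-to-palladium exchange gives a C7-bound enolate of divalent palladium whose only β-hydrogen is H7a, so syn β-hydride elimination should restore C7=C7a as a vinylogous ester (as known for silyl enol ethers of cyclic β-alkoxy ketones), the terminal alkene is tolerated without reoxidant or added nucleophile, and C3a is locked once O1 sits on an sp2 carbon.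

Step 8
Reactants: 13 (2R,3S,3aS)-3a-allyl-5,7-dimethoxy-2-methyl-3-(3,4,5-trimethoxyphenyl)-3,3a-dihydro-1-benzofuran-6(2H)-one
Product: 15 (2R,3S,3aR,5S)-3a-allyl-5,7-dimethoxy-2-methyl-3-(3,4,5-trimethoxyphenyl)-3,3a,4,5-tetrahydro-1-benzofuran-6(2H)-one (target), via copper enolate 14 (not isolated)
Conditions: [(Ph3P)CuH]6 (0.2 equiv of hexamer), THF/toluene, 0 °C; then t-BuCO2H, −78 °C; pH 7 buffer work-up
Reagents that add atoms: hexameric triphenylphosphine copper hydride, one unit [CuH].P(c1ccccc1)(c1ccccc1)c1ccccc1 (its copper is carried only in 14; 15 gains hydrogen only)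
Why: Conjugate reduction with a monovalent copper hydride: hydride should add only to C4, the β-carbon of the one Michael-competent arm (C7=C7a is a fully substituted vinylogous ester, the allyl group is unactivated), and the copper enolate is protonated at −78 °C on the face opposite the pseudo-axial 3a-allyl group, which is 1,3 to C5, so that the 5-methoxy group ends up cis to allyl (5S), a cold buffered work-up guarding against epimerisation at this α-keto centre.

**Compound list**
1 | 3,4,5-trimethoxyphenylacetic acid | COc1cc(CC(=O)O)cc(OC)c1OC | starting material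
2 | 1-(imidazol-1-yl)-2-(3,4,5-trimethoxyphenyl)ethanone (acyl imidazolide, not isolated) | COc1cc(CC(=O)n2ccnc2)cc(OC)c1OC | intermediate
3 | N-methoxy-N-methyl-2-(3,4,5-trimethoxyphenyl)acetamide | COc1cc(CC(=O)N(C)OC)cc(OC)c1OC | intermediate
4 | bromomagnesium hemiaminal chelate of 3 with MeMgBr (not isolated) | COc1cc(CC(C)(O[Mg]Br)N(C)OC)cc(OC)c1OC | intermediate
5 | 1-(3,4,5-trimethoxyphenyl)propan-2-one | COc1cc(CC(C)=O)cc(OC)c1OC | intermediate
6 | (Z)-tert-butyldimethyl{[1-(3,4,5-trimethoxyphenyl)prop-1-en-2-yl]oxy}silane | COc1cc(/C=C(/C)O[Si](C)(C)C(C)(C)C)cc(OC)c1OC | intermediate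
7 | 4-allyl-2,6-dimethoxyphenol | C=CCc1cc(OC)c(O)c(OC)c1 | starting material
8 | 4-allyl-2,6-dimethoxy-4-[2-oxo-1-(3,4,5-trimethoxyphenyl)propyl]cyclohexa-2,5-dien-1-one, racemic | C=CCC1(C=C(OC)C(=O)C(OC)=C1)C(C(C)=O)c1cc(OC)c(OC)c(OC)c1 | intermediate
9 | 4-allyl-4-[(1S,2R)-2-hydroxy-1-(3,4,5-trimethoxyphenyl)propyl]-2,6-dimethoxycyclohexa-2,5-dien-1-one | C=CCC1(C=C(OC)C(=O)C(OC)=C1)[C@@H]([C@@H](C)O)c1cc(OC)c(OC)c(OC)c1 | intermediate
10 | potassium alkoxide of 9 (not isolated) | C=CCC1(C=C(OC)C(=O)C(OC)=C1)[C@@H]([C@@H](C)[O-])c1cc(OC)c(OC)c(OC)c1.[K+] | intermediate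
11 | potassium (2R,3S,3aS,7aS)-3a-allyl-5,7-dimethoxy-2-methyl-3-(3,4,5-trimethoxyphenyl)-2,3,3a,7a-tetrahydro-1-benzofuran-6-olate (cis-fused dienolate, not isolated) | C=CC[C@]12C=C(OC)C([O-])=C(OC)[C@H]1O[C@H](C)[C@H]2c1cc(OC)c(OC)c(OC)c1.[K+] | intermediate
12 | (2R,3S,3aS,7aS)-3a-allyl-5,7-dimethoxy-2-methyl-3-(3,4,5-trimethoxyphenyl)-6-(trimethylsilyloxy)-2,3,3a,7a-tetrahydro-1-benzofuran | C=CC[C@]12C=C(OC)C(O[Si](C)(C)C)=C(OC)[C@H]1O[C@H](C)[C@H]2c1cc(OC)c(OC)c(OC)c1 | intermediate
13 | (2R,3S,3aS)-3a-allyl-5,7-dimethoxy-2-methyl-3-(3,4,5-trimethoxyphenyl)-3,3a-dihydro-1-benzofuran-6(2H)-one | C=CC[C@]12C=C(OC)C(=O)C(OC)=C1O[C@H](C)[C@H]2c1cc(OC)c(OC)c(OC)c1 | intermediate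
14 | copper enolate of 15 (monovalent copper, phosphine ligands omitted, not isolated) | C=CC[C@]12CC(OC)=C(O[Cu])C(OC)=C1O[C@H](C)[C@H]2c1cc(OC)c(OC)c(OC)c1 | intermediate
15 | (2R,3S,3aR,5S)-3a-allyl-5,7-dimethoxy-2-methyl-3-(3,4,5-trimethoxyphenyl)-3,3a,4,5-tetrahydro-1-benzofuran-6(2H)-one | C=CC[C@]12C[C@H](OC)C(=O)C(OC)=C1O[C@H](C)[C@H]2c1cc(OC)c(OC)c(OC)c1 | target

Total step count: 8. Longest linear sequence: 8 steps (1 to 15; phenol 7 enters at step 4).

**Steps most likely to fail**

Step 4. The oxidant may consume the electron-rich enol ether before the phenol is activated, the carbon nucleophile may add at a methoxy-bearing ortho carbon instead of the para carbon, or the acidic medium may desilylate 6 first. The fallback sets out from phenol 7 and separates oxidation from C–C bond formation. Phenol 7 alone is oxidised with PhI(OAc)2 in methanol at −20 °C to the ortho-quinone monoketal 4-allyl-2,6,6-trimethoxycyclohexa-2,4-dien-1-one F1, which is kept cold and used at once because it dimerises on standing. It is then ionised with catalytic Me3SiOTf in CH2Cl2 at −78 °C in the presence of 6, so that the same cation meets the enol ether in the absence of oxidant; this returns to the route at 8.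

Step 6. Discrimination between the two enone arms by the C3 aryl group may be poor, or equilibration may be incomplete before silylation so that a kinetic mixture is fixed. The fallback sets out from 9 and puts arm selection under reagent control. A chiral BINOL-derived phosphoric acid (either enantiomer of TRIP screened, toluene, rt), of the kind known to desymmetrise cyclohexadienones with a hydroxyalkyl chain by oxa-Michael addition, should give the bicyclic ketone (2R,3S,3aS,7aS)-3a-allyl-5,7-dimethoxy-2-methyl-3-(3,4,5-trimethoxyphenyl)-3,3a,7,7a-tetrahydro-1-benzofuran-6(2H)-one F2 as a mixture of C7 epimers. Soft enolisation (Me3SiOTf, Et3N, CH2Cl2, −78 °C) removes the C7 centre and returns to the route at 12.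

Step 5. Enolisation at the hindered C3 may be slower than reduction, so that the dynamic resolution stalls as a plain kinetic resolution, or hydride may be transferred to the dienone carbonyl. The fallback sets out from racemic 8 and gives up epimerisation during the reduction. Corey–Bakshi–Shibata reduction ((S)-Me-CBS oxazaborolidine, catecholborane, toluene, −78 °C) under reagent control should convert both ketone enantiomers into (2R)-carbinols, namely 9 and its C3 epimer 4-allyl-4-[(1R,2R)-2-hydroxy-1-(3,4,5-trimethoxyphenyl)propyl]-2,6-dimethoxycyclohexa-2,5-dien-1-one F3. These are diastereomers and are separated by chromatography; 9 rejoins the route, while F3 is oxidised back with Dess–Martin periodinane and epimerised with DBU to racemic 8 for another pass.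

**Further compounds**
F1 | step 4 | 4-allyl-2,6,6-trimethoxycyclohexa-2,4-dien-1-one | C=CCC1=CC(OC)(OC)C(=O)C(OC)=C1
F2 | step 6 | (2R,3S,3aS,7aS)-3a-allyl-5,7-dimethoxy-2-methyl-3-(3,4,5-trimethoxyphenyl)-3,3a,7,7a-tetrahydro-1-benzofuran-6(2H)-one, mixture of C7 epimers | C=CC[C@]12C=C(OC)C(=O)C(OC)[C@H]1O[C@H](C)[C@H]2c1cc(OC)c(OC)c(OC)c1
F3 | step 5 | 4-allyl-4-[(1R,2R)-2-hydroxy-1-(3,4,5-trimethoxyphenyl)propyl]-2,6-dimethoxycyclohexa-2,5-dien-1-one | C=CCC1(C=C(OC)C(=O)C(OC)=C1)[C@H]([C@@H](C)O)c1cc(OC)c(OC)c(OC)c1
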